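**Retrosynthetic overview**

1. The target is a single 25-membered lactone ring (24 carbons plus the ring oxygen) with no stereocentre. The plan rests on C13, a plain CH2 that sits half-way round the ring opposite the ester, between the C1–C12 acyl chain and the C14–C24 alkoxy chain.
2. Cutting C12–C13 and C13–C14 turns C13 into a methylene dianion equivalent, bis(phenylsulfonyl)methane, and leaves an open-chain ester with a primary bromide at C12 and another at C14.
3. That ester is cut at the C1–O bond into 12-bromododecanoic acid and 11-bromoundecan-1-ol.
4. Order of events: the ester bond first; then the only ring is closed by the second of two alkylations at C13; then both sulfonyl groups are removed reductively.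

Key step: step 2

Remark on numbering: C1 is the lactone carbonyl carbon and C24 the carbon on the ring oxygen; this numbering is kept for all intermediates.

**Route**

Step 1
Reactants: 1 12-bromododecanoic acid; 2 11-bromoundecan-1-ol
Product: 3 11-bromoundecyl 12-bromododecanoate
Conditions: DCC (1.1 equiv), DMAP (0.1 equiv), CH2Cl2, 0 °C to rt
Reagents that add atoms: none
Why: Steglich esterification of an unhindered acid with a primary alcohol, in which DMAP passes the carbodiimide-activated acyl group to the alcohol while both primary bromides stay untouched under these neutral, room-temperature conditions.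

Step 2
Reactants: 3 11-bromoundecyl 12-bromododecanoate; 4 bis(phenylsulfonyl)methane
Product: 7 13,13-bis(phenylsulfonyl)-24-tetracosanolide, via 11-bromoundecyl 13,13-bis(phenylsulfonyl)tridecanoate 5 (not isolated), via 12,12-bis(phenylsulfonyl)dodecyl 12-bromododecanoate 6 (not isolated)
Conditions: Cs2CO3 (5 equiv), 4 Å sieves, dry DMF, 3 at about 2 mM, 70 °C; 4 (1.0 equiv) in DMF added by syringe pump over about 40 h, then a further 24 h at 70 °C
Reagents that add atoms: none
Why: Cs2CO3 in DMF deprotonates 4, a carbon acid far stronger than the ester α-CH2, and its carbanion displaces one primary bromide of 3 by SN2 to give the regioisomeric monoalkylated bromides 5 (C12–C13 formed first) and 6 (C13–C14 formed first). Each is deprotonated again at C13, and the tertiary carbanion displaces the remaining primary bromide at the far end of the chain, forming the other bond and closing the 25-membered ring in an end-to-end exo-tet SN2 macrocyclisation; 5 and 6 converge on the same product 7. The closest known reaction type is the geminal dialkylation of active-methylene compounds (malonates, bis-sulfonylmethanes) with α,ω-dihalides, together with the carbonate-mediated intramolecular alkylation of stabilised carbanions used to close large rings. No stereocentre arises, because C13 carries two identical sulfonyl groups. The selectivity needed is ring closure over chain growth and over capping of the second bromide by another carbanion of 4; it should be secured by holding 3 near 2 mM (below the effective molarity expected for a strain-free large ring), by feeding 4 slowly in a one-to-one amount so that its free carbanion stays scarce, and by the flexible polymethylene chains that end in unhindered primary carbons. The ester should survive because the delocalised, hindered carbanion does not acylate and dry carbonate does not saponify.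

Step 3
Reactants: 7 13,13-bis(phenylsulfonyl)-24-tetracosanolide
Product: 9 24-tetracosanolide, via 13-(phenylsulfonyl)-24-tetracosanolide 8 (not isolated)
Conditions: 6% Na(Hg) (excess), Na2HPO4 (excess), MeOH–THF 1:3, −20 °C to 0 °C
Reagents that add atoms: none
Why: Reductive desulfonylation by electron transfer from Na(Hg), in which loss of the first sulfinate gives a sulfonyl-stabilised carbanion that is protonated to racemic mono-sulfone 8, whose remaining C–S bond is cleaved in the same way, while Na2HPO4 buffers the methoxide formed so that the unstrained lactone should not be methanolysed at low temperature.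

**Compound list**

1 | 12-bromododecanoic acid | OC(=O)CCCCCCCCCCCBr | starting material
2 | 11-bromoundecan-1-ol | OCCCCCCCCCCCBr | starting material
3 | 11-bromoundecyl 12-bromododecanoate | BrCCCCCCCCCCCC(=O)OCCCCCCCCCCCBr | intermediate
4 | bis(phenylsulfonyl)methane | O=S(=O)(CS(=O)(=O)c1ccccc1)c1ccccc1 | starting material
5 | 11-bromoundecyl 13,13-bis(phenylsulfonyl)tridecanoate | O=C(CCCCCCCCCCCC(S(=O)(=O)c1ccccc1)S(=O)(=O)c1ccccc1)OCCCCCCCCCCCBr | intermediate (not isolated)
6 | 12,12-bis(phenylsulfonyl)dodecyl 12-bromododecanoate | BrCCCCCCCCCCCC(=O)OCCCCCCCCCCCC(S(=O)(=O)c1ccccc1)S(=O)(=O)c1ccccc1 | intermediate (not isolated)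
7 | 13,13-bis(phenylsulfonyl)-24-tetracosanolide (14,14-bis(phenylsulfonyl)oxacyclopentacosan-2-one) | O=C1CCCCCCCCCCCC(S(=O)(=O)c2ccccc2)(S(=O)(=O)c2ccccc2)CCCCCCCCCCCO1 | intermediate
8 | 13-(phenylsulfonyl)-24-tetracosanolide, racemic at C13 | O=C1CCCCCCCCCCCC(S(=O)(=O)c2ccccc2)CCCCCCCCCCCO1 | intermediate (not isolated)
9 | 24-tetracosanolide (oxacyclopentacosan-2-one) | O=C1CCCCCCCCCCCCCCCCCCCCCCCO1 | target

**Totals**

Total step count: 3. Longest linear sequence: 3 steps (1 or 2, then 3, 7, 9).

**Steps most likely to fail, with fallbacks**

Step 2 (highest risk). What may go wrong: chain growth between molecules in place of ring closure, capping of the second bromide by a further carbanion of 4, and a slow second displacement by the hindered tertiary carbanion at C13. The fallback makes the two C–C bonds in separate operations, so that no intermolecular alkylation has to run under dilution. It sets out from 2 and 4. Compound 4, used in excess with K2CO3 in DMF at 60 °C, is monoalkylated by 2 to give 12,12-bis(phenylsulfonyl)dodecan-1-ol F1, which fixes C13–C14. F1 is esterified with 1 (DCC, DMAP, CH2Cl2) to give 6, here isolated and purified as a single compound. A solution of 6 is then added by syringe pump to Cs2CO3 in DMF at 70 °C, which closes C12–C13 intramolecularly, and the route is rejoined at 7.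

Step 3. What may go wrong: opening of the lactone by methoxide that builds up during the reduction, or stalling after loss of only one sulfonyl group. The fallback takes the ester out of the reduction and closes the ring again at the ester bond. It sets out from 7. Saponification (LiOH, THF–H2O, then dilute HCl) should give 24-hydroxy-13,13-bis(phenylsulfonyl)tetracosanoic acid F2. Na(Hg) with Na2HPO4 in MeOH–THF, now at room temperature and with a large excess of reagent since no ester is at risk, should remove both sulfonyl groups by way of racemic 24-hydroxy-13-(phenylsulfonyl)tetracosanoic acid F3, not isolated, to give 24-hydroxytetracosanoic acid F4. Yamaguchi macrolactonisation follows: 2,4,6-trichlorobenzoyl chloride and Et3N in THF give 24-hydroxytetracosanoic 2,4,6-trichlorobenzoic anhydride F5, not isolated, which is added slowly to DMAP in toluene at reflux under high dilution. The route is rejoined at 9.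

Step 1. What may go wrong: rearrangement of the carbodiimide-activated acid to an unreactive N-acylurea, and carry-over of urea into the non-polar ester. The fallback activates the acid in a separate step. It sets out from 1. Oxalyl chloride with catalytic DMF in CH2Cl2 should give 12-bromododecanoyl chloride F6, which acylates 2 in CH2Cl2 with pyridine at 0 °C and rejoins the route at 3.

**Further compounds**

F1 | step 2 | 12,12-bis(phenylsulfonyl)dodecan-1-ol | OCCCCCCCCCCCC(S(=O)(=O)c1ccccc1)S(=O)(=O)c1ccccc1
F2 | step 3 | 24-hydroxy-13,13-bis(phenylsulfonyl)tetracosanoic acid | OC(=O)CCCCCCCCCCCC(S(=O)(=O)c1ccccc1)(S(=O)(=O)c1ccccc1)CCCCCCCCCCCO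
F3 | step 3 | 24-hydroxy-13-(phenylsulfonyl)tetracosanoic acid, racemic at C13 | OC(=O)CCCCCCCCCCCC(S(=O)(=O)c1ccccc1)CCCCCCCCCCCO
F4 | step 3 | 24-hydroxytetracosanoic acid | OC(=O)CCCCCCCCCCCCCCCCCCCCCCCO
F5 | step 3 | 24-hydroxytetracosanoic 2,4,6-trichlorobenzoic anhydride | OCCCCCCCCCCCCCCCCCCCCCCCC(=O)OC(=O)c1c(Cl)cc(Cl)cc1Cl
F6 | step 1 | 12-bromododecanoyl chloride | ClC(=O)CCCCCCCCCCCBr
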